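**Retrosynthetic overview**

1. Locants used here: ring C1 (CH carrying the side chain), C2 (CH–O), C3 (C=O), C4 (C–CH3), C5 (epoxide CH), C6 (CH2); side chain C7 (=CH2), C8 (CH–O). Target ⇐ double senecioylation of diol 19 ⇐ C2–OH by enolate hydroxylation of cis-epoxy ketone 16 ⇐ C4–C5 oxirane by hydroxyl-directed epoxidation of cis-allylic alcohol 14 ⇐ enone 13.
2. Key disconnection C6–C5 (ring CH2 to the future epoxide CH, the enone β-carbon at this stage): 13 ⇐ cyclobutanol 10 by rhodium-catalysed enantioselective C–C cleavage, 6-endo conjugate ring closure and loss of chloride.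
3. Enabling feature: without the C2 oxygen, C1 carries two CH2 arms (C2 and C6) that can both end on C3, so the six-membered ring C1–C6 contracts to a 3-substituted cyclobutanol (ring C3–C2–C1–C6) with a mirror plane through C1 and C3. Choosing which CH2–C3 bond breaks sets C1, and the strain of the four-membered ring pays for the C6–C5 bond.
4. 10 ⇐ cyclobutanone 7 (ethynyl addition, then carbomagnesiation/chlorination) ⇐ 3-oxocyclobutanecarboxylic acid 1 + 2-bromoallyl alcohol 2 (decarboxylative vinylation), with C8 from an asymmetric allylation and the prenyl end from cross-metathesis.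
5. Order of rings: cyclobutane (purchased) → cyclohexenone (step 8) → oxirane (step 10).

Key step: step 8

Remark on the chemistry (assumption): (R)-DTBM-SEGPHOS is taken to cleave the ring bond that leads to (5R)-13; the sense of induction cannot be predicted with confidence and the mirror-image ligand is used if it proves opposite. TBS = tert-butyldimethylsilyl. Rhodium species 11 and 12 are drawn without the diphosphine.

**Route**

Step 1
Reactants: 1 3-oxocyclobutane-1-carboxylic acid; 2 2-bromoprop-2-en-1-ol
Product: 3 3-(3-hydroxyprop-1-en-2-yl)cyclobutan-1-one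
Conditions: Ir[dF(CF3)ppy]2(dtbbpy)PF6 (1 mol%), NiCl2·glyme (5 mol%), dtbbpy (5 mol%), DBU, DMSO, blue LEDs, rt
Reagents that add atoms: none
Why: Photoredox/nickel dual-catalysed decarboxylative sp3–sp2 cross-coupling of a secondary carboxylic acid with a vinyl bromide, in which the carboxylate is oxidised to the 3-oxocyclobutyl radical that nickel joins to the alkenyl group, and the product is achiral so no stereocentre is at stake.

Step 2
Reactants: 3 3-(3-hydroxyprop-1-en-2-yl)cyclobutan-1-one
Product: 4 2-(3-oxocyclobutyl)prop-2-enal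
Conditions: MnO2 (activated, excess), CH2Cl2, rt
Reagents that add atoms: none
Why: Allylic oxidation with manganese dioxide acts only on the primary allylic alcohol and leaves the cyclobutanone alone, and no stereocentre is formed.

Step 3
Reactants: 4 2-(3-oxocyclobutyl)prop-2-enal
Product: 5 3-[(3R)-3-hydroxyhexa-1,5-dien-2-yl]cyclobutan-1-one
Conditions: (R)-BINOL (20 mol%), Ti(OiPr)4 (10 mol%), 4 Å MS, allylSnBu3, CH2Cl2, −20 °C; aq. NaHCO3
Reagents that add atoms: allyltributylstannane, C=CC[Sn](CCCC)(CCCC)CCCC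
Why: Keck asymmetric allylation, in which the BINOL–titanium Lewis acid activates only the aldehyde (the ketone is inert) and the (R)-ligand should deliver allyl to the face that gives the (R)-carbinol, as it does for benzaldehyde and other aldehydes whose carbonyl substituent is an sp2 carbon.

Step 4
Reactants: 5 3-[(3R)-3-hydroxyhexa-1,5-dien-2-yl]cyclobutan-1-one
Product: 6 3-[(3R)-3-hydroxy-6-methylhepta-1,5-dien-2-yl]cyclobutan-1-one
Conditions: second-generation Grubbs catalyst (H2IMes)(PCy3)Cl2Ru=CHPh (5 mol%), 2-methylbut-2-ene (excess), CH2Cl2, 40 °C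
Reagents that add atoms: 2-methylbut-2-ene, CC=C(C)C
Why: Olefin cross-metathesis of the monosubstituted terminal alkene with 2-methylbut-2-ene installs the prenyl terminus, while the hindered 1,1-disubstituted alkene should not react and the carbinol centre is untouched.

Step 5
Reactants: 6 3-[(3R)-3-hydroxy-6-methylhepta-1,5-dien-2-yl]cyclobutan-1-one
Product: 7 3-[(3R)-3-(TBSO)-6-methylhepta-1,5-dien-2-yl]cyclobutan-1-one
Conditions: TBSCl, imidazole, DMF, rt
Reagents that add atoms: tert-butyl(chloro)dimethylsilane, CC(C)(C)[Si](C)(C)Cl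
Why: Standard silylation of the secondary allylic alcohol, needed because a free secondary alcohol would be oxidised through β-hydride elimination of its rhodium alkoxide in step 8.

Step 6
Reactants: 7 3-[(3R)-3-(TBSO)-6-methylhepta-1,5-dien-2-yl]cyclobutan-1-one
Product: 8 cis-3-[(3R)-3-(TBSO)-6-methylhepta-1,5-dien-2-yl]-1-ethynylcyclobutan-1-ol (hydroxyl cis to the side chain)
Conditions: HC≡CMgBr, THF, −78 °C → 0 °C; H2O
Reagents that add atoms: ethynylmagnesium bromide, C#C[Mg]Br
Why: 1,2-Addition of an alkynyl Grignard reagent to a 3-substituted cyclobutanone, which should occur on the face of the puckered ring anti to the 3-substituent and so give the cyclobutanol with hydroxyl cis to the side chain, the minor trans isomer being removed by chromatography.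

Step 7
Reactants: 8 cis-3-[(3R)-3-(TBSO)-6-methylhepta-1,5-dien-2-yl]-1-ethynylcyclobutan-1-ol
Product: 10 cis-1-[(Z)-1-chloroprop-1-en-2-yl]-3-[(3R)-3-(TBSO)-6-methylhepta-1,5-dien-2-yl]cyclobutan-1-ol, via vinylmagnesium chelate 9 (not isolated)
Conditions: MeMgBr (4 equiv), CuI (20 mol%), THF, 0 °C → 40 °C; then NCS, −30 °C → rt; H2O
Reagents that add atoms: methylmagnesium bromide, C[Mg]Br; N-chlorosuccinimide, O=C1CCC(=O)N1Cl
Why: Copper-catalysed anti-carbomagnesiation of a propargylic alkoxide places methyl on the alkyne carbon next to the carbinol and magnesium on the terminus inside a five-membered O–Mg chelate, and electrophilic chlorination with retention should give the (Z)-chloroalkene, whose geometry is of no consequence later.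

Step 8
Reactants: 10 cis-1-[(Z)-1-chloroprop-1-en-2-yl]-3-[(3R)-3-(TBSO)-6-methylhepta-1,5-dien-2-yl]cyclobutan-1-ol
Product: 13 (5R)-5-[(3R)-3-(TBSO)-6-methylhepta-1,5-dien-2-yl]-2-methylcyclohex-2-en-1-one, via alkylrhodium chloroenone 11 (not isolated), via rhodium enolate 12 (not isolated)
Conditions: [Rh(OH)(cod)]2 (2.5 mol%), (R)-DTBM-SEGPHOS (6 mol%), Cs2CO3 (1.2 equiv), toluene, 60 °C
Reagents that add atoms: none
Why: Proposed new method: the monovalent rhodium alkoxide of 10 undergoes β-carbon elimination of one of the two ring CH2–C(OH) bonds, driven by release of cyclobutane strain, to give primary alkylrhodium 11 carrying a β-chloro enone, whose alkyl group adds to the enone β-carbon (the CHCl carbon) to form the ring-closing C6–C5 bond and rhodium enolate 12, which expels chloride to give enone 13 while Cs2CO3 returns Rh–Cl to the alkoxide. The closest known reaction type is the rhodium/diphosphine-catalysed enantioselective ring opening of prochiral tert-cyclobutanols by β-carbon elimination followed by intramolecular 1,4-addition of the alkylrhodium to a tethered allenyl ketone to give cyclohexenones, joined here to the β-heteroatom elimination that ends many rhodium addition–elimination cycles. The six-membered carbocycle is closed by a 6-endo-trig conjugate carbometalation. The only new stereocentre, the ring carbon bearing the side chain, is set by the chiral diphosphine, which chooses between two CH2–C(OH) bonds that are mirror-related except for the remote silyloxy centre, and this demands the single cis diastereomer of 10 because the trans isomer would give the epimer with the same catalyst. The step needs 6-endo over 5-exo closure, secured by the polarisation of the enone that sends the nucleophilic alkyl group to the β-carbon and rhodium to oxygen, and it needs the intramolecular addition to outrun protonation or β-hydride elimination of 11. The alkene geometry of the chloroalkene is erased in 12, so the step is convergent with respect to it.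

Step 9
Reactants: 13 (5R)-5-[(3R)-3-(TBSO)-6-methylhepta-1,5-dien-2-yl]-2-methylcyclohex-2-en-1-one
Product: 14 (1R,5R)-5-[(3R)-3-(TBSO)-6-methylhepta-1,5-dien-2-yl]-2-methylcyclohex-2-en-1-ol
Conditions: NaBH4, CeCl3·7H2O, MeOH, −78 °C → 0 °C
Reagents that add atoms: none
Why: Luche 1,2-reduction, in which hydride should add axially to the half-chair that holds the side chain equatorial and give the alcohol cis to the side chain, as (R)-carvone gives cis-carveol.

Step 10
Reactants: 14 (1R,5R)-5-[(3R)-3-(TBSO)-6-methylhepta-1,5-dien-2-yl]-2-methylcyclohex-2-en-1-ol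
Product: 15 (1R,2R,4S,6S)-4-[(3R)-3-(TBSO)-6-methylhepta-1,5-dien-2-yl]-1-methyl-7-oxabicyclo[4.1.0]heptan-2-ol
Conditions: VO(acac)2 (5 mol%), tBuOOH (in decane), CH2Cl2, 0 °C → rt
Reagents that add atoms: tert-butyl hydroperoxide, CC(C)(C)OO
Why: Vanadium-catalysed hydroxyl-directed epoxidation delivers oxygen to the ring alkene from the face of the allylic hydroxyl, hence cis to the side chain, and leaves the two side-chain alkenes, which have no free allylic hydroxyl, untouched.

Step 11
Reactants: 15 (1R,2R,4S,6S)-4-[(3R)-3-(TBSO)-6-methylhepta-1,5-dien-2-yl]-1-methyl-7-oxabicyclo[4.1.0]heptan-2-ol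
Product: 16 (1S,4R,6S)-4-[(3R)-3-(TBSO)-6-methylhepta-1,5-dien-2-yl]-1-methyl-7-oxabicyclo[4.1.0]heptan-2-one
Conditions: (nPr4N)RuO4 (5 mol%), NMO, 4 Å MS, CH2Cl2, rt
Reagents that add atoms: none
Why: Ley–Griffith oxidation converts the secondary epoxy alcohol into the α,β-epoxy ketone under neutral conditions that spare the oxirane and the silyl ether, the carbinol stereocentre having done its directing work.

Step 12
Reactants: 16 (1S,4R,6S)-4-[(3R)-3-(TBSO)-6-methylhepta-1,5-dien-2-yl]-1-methyl-7-oxabicyclo[4.1.0]heptan-2-one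
Product: 18 (1S,3S,4S,6S)-3-hydroxy-4-[(3R)-3-(TBSO)-6-methylhepta-1,5-dien-2-yl]-1-methyl-7-oxabicyclo[4.1.0]heptan-2-one, via potassium enolate 17 (not isolated)
Conditions: KN(SiMe3)2, THF, −78 °C; then 2-(benzenesulfonyl)-3-phenyloxaziridine, −78 °C; AcOH
Reagents that add atoms: 2-(benzenesulfonyl)-3-phenyloxaziridine, O=S(=O)(c1ccccc1)N1OC1c1ccccc1
Why: Davis enolate hydroxylation, in which deprotonation can occur only at the CH2 beside the ketone because the other α-carbon is the fully substituted oxirane carbon, and the oxaziridine should attack the enolate anti to the neighbouring side chain and to the oxirane oxygen, giving the hydroxyl trans to the side chain.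

Step 13
Reactants: 18 (1S,3S,4S,6S)-3-hydroxy-4-[(3R)-3-(TBSO)-6-methylhepta-1,5-dien-2-yl]-1-methyl-7-oxabicyclo[4.1.0]heptan-2-one
Product: 19 (1S,3S,4S,6S)-3-hydroxy-4-[(3R)-3-hydroxy-6-methylhepta-1,5-dien-2-yl]-1-methyl-7-oxabicyclo[4.1.0]heptan-2-one
Conditions: HF·pyridine, pyridine, THF, 0 °C → rt
Reagents that add atoms: none
Why: Buffered fluoride desilylation cleaves the silyl ether without base, so the α-hydroxy ketone and the oxirane are not exposed to epimerising or ring-opening conditions.

Step 14
Reactants: 19 (1S,3S,4S,6S)-3-hydroxy-4-[(3R)-3-hydroxy-6-methylhepta-1,5-dien-2-yl]-1-methyl-7-oxabicyclo[4.1.0]heptan-2-one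
Product: 20 (1S,3S,4S,6S)-1-methyl-4-{(3R)-6-methyl-3-[(3-methylbut-2-enoyl)oxy]hepta-1,5-dien-2-yl}-2-oxo-7-oxabicyclo[4.1.0]heptan-3-yl 3-methylbut-2-enoate (target)
Conditions: 3-methylbut-2-enoic acid (3 equiv), DCC, DMAP (cat.), CH2Cl2, 0 °C → rt
Reagents that add atoms: 3-methylbut-2-enoic acid, CC(C)=CC(=O)O
Why: Steglich esterification acylates both secondary hydroxyls in one operation and is chosen over the acid chloride with an amine base to avoid the vinylketene pathway that would move the double bond out of conjugation, and no stereocentre is touched.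

**Compound list**

1 | 3-oxocyclobutane-1-carboxylic acid | O=C1CC(C1)C(=O)O | starting material
2 | 2-bromoprop-2-en-1-ol | C=C(Br)CO | starting material
3 | 3-(3-hydroxyprop-1-en-2-yl)cyclobutan-1-one | OCC(=C)C1CC(=O)C1 | intermediate
4 | 2-(3-oxocyclobutyl)prop-2-enal | O=CC(=C)C1CC(=O)C1 | intermediate
5 | 3-[(3R)-3-hydroxyhexa-1,5-dien-2-yl]cyclobutan-1-one | C=C([C@@H](CC=C)O)C1CC(=O)C1 | intermediate
6 | 3-[(3R)-3-hydroxy-6-methylhepta-1,5-dien-2-yl]cyclobutan-1-one | C=C([C@@H](CC=C(C)C)O)C1CC(=O)C1 | intermediate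
7 | 3-[(3R)-3-(tert-butyldimethylsilyloxy)-6-methylhepta-1,5-dien-2-yl]cyclobutan-1-one | C=C([C@@H](CC=C(C)C)O[Si](C)(C)C(C)(C)C)C1CC(=O)C1 | intermediate
8 | cis-3-[(3R)-3-(tert-butyldimethylsilyloxy)-6-methylhepta-1,5-dien-2-yl]-1-ethynylcyclobutan-1-ol (OH cis to the side chain) | O[C@@]1(C#C)C[C@@H](C(=C)[C@@H](CC=C(C)C)O[Si](C)(C)C(C)(C)C)C1 | intermediate
9 | bromomagnesium alkoxide of the cyclobutanol carrying a (Z)-2-(bromomagnesio)-1-methylvinyl group, O–Mg/C–Mg chelate (not isolated) | Br[Mg]O[C@@]1(/C(C)=C\[Mg]Br)C[C@@H](C(=C)[C@@H](CC=C(C)C)O[Si](C)(C)C(C)(C)C)C1 | intermediate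
10 | cis-1-[(Z)-1-chloroprop-1-en-2-yl]-3-[(3R)-3-(tert-butyldimethylsilyloxy)-6-methylhepta-1,5-dien-2-yl]cyclobutan-1-ol | O[C@@]1(/C(C)=C\Cl)C[C@@H](C(=C)[C@@H](CC=C(C)C)O[Si](C)(C)C(C)(C)C)C1 | intermediate
11 | ring-opened primary alkylrhodium species: open-chain (Z)-β-chloro-α-methyl enone with a CH2–Rh group on the carbon that bears the side chain (not isolated) | C=C([C@@H](CC=C(C)C)O[Si](C)(C)C(C)(C)C)[C@H](C[Rh])CC(=O)/C(C)=C\Cl | intermediate
12 | rhodium enolate of the cyclised 3-chloro-2-methylcyclohexanone, either configuration at the CHCl carbon (not isolated) | C=C([C@@H](CC=C(C)C)O[Si](C)(C)C(C)(C)C)[C@@H]1CC(Cl)C(C)=C(O[Rh])C1 | intermediate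
13 | (5R)-5-[(3R)-3-(tert-butyldimethylsilyloxy)-6-methylhepta-1,5-dien-2-yl]-2-methylcyclohex-2-en-1-one | C=C([C@@H](CC=C(C)C)O[Si](C)(C)C(C)(C)C)[C@@H]1CC=C(C)C(=O)C1 | intermediate
14 | (1R,5R)-5-[(3R)-3-(tert-butyldimethylsilyloxy)-6-methylhepta-1,5-dien-2-yl]-2-methylcyclohex-2-en-1-ol | C=C([C@@H](CC=C(C)C)O[Si](C)(C)C(C)(C)C)[C@@H]1CC=C(C)[C@H](O)C1 | intermediate
15 | (1R,2R,4S,6S)-4-[(3R)-3-(tert-butyldimethylsilyloxy)-6-methylhepta-1,5-dien-2-yl]-1-methyl-7-oxabicyclo[4.1.0]heptan-2-ol | C=C([C@@H](CC=C(C)C)O[Si](C)(C)C(C)(C)C)[C@@H]1C[C@@H]2O[C@]2(C)[C@H](O)C1 | intermediate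
16 | (1S,4R,6S)-4-[(3R)-3-(tert-butyldimethylsilyloxy)-6-methylhepta-1,5-dien-2-yl]-1-methyl-7-oxabicyclo[4.1.0]heptan-2-one | C=C([C@@H](CC=C(C)C)O[Si](C)(C)C(C)(C)C)[C@@H]1C[C@@H]2O[C@]2(C)C(=O)C1 | intermediate
17 | potassium enolate of 16 toward the ring CH2 (not isolated) | C=C([C@@H](CC=C(C)C)O[Si](C)(C)C(C)(C)C)[C@@H]1C[C@@H]2O[C@]2(C)C(O[K])=C1 | intermediate
18 | (1S,3S,4S,6S)-3-hydroxy-4-[(3R)-3-(tert-butyldimethylsilyloxy)-6-methylhepta-1,5-dien-2-yl]-1-methyl-7-oxabicyclo[4.1.0]heptan-2-one | C=C([C@@H](CC=C(C)C)O[Si](C)(C)C(C)(C)C)[C@@H]1C[C@@H]2O[C@]2(C)C(=O)[C@H]1O | intermediate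
19 | (1S,3S,4S,6S)-3-hydroxy-4-[(3R)-3-hydroxy-6-methylhepta-1,5-dien-2-yl]-1-methyl-7-oxabicyclo[4.1.0]heptan-2-one | C=C([C@@H](CC=C(C)C)O)[C@@H]1C[C@@H]2O[C@]2(C)C(=O)[C@H]1O | intermediate
20 | (1S,3S,4S,6S)-1-methyl-4-{(3R)-6-methyl-3-[(3-methylbut-2-enoyl)oxy]hepta-1,5-dien-2-yl}-2-oxo-7-oxabicyclo[4.1.0]heptan-3-yl 3-methylbut-2-enoate | C=C([C@@H](CC=C(C)C)OC(=O)C=C(C)C)[C@@H]1C[C@@H]2O[C@]2(C)C(=O)[C@H]1OC(=O)C=C(C)C | target

**Step count and risks**

Total step count: 14. Longest linear sequence: 14 steps (1 → 20).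

Step 8 (Proposed new method). Discrimination between the two ring CH2–C(OH) bonds may be weak or of the wrong sense. The alkylrhodium may also be protonated, or lose a β-hydride toward the tertiary C–H, before it closes the ring, and the alkoxide may expel the alkenyl group instead of opening the ring. The fallback uses known chemistry, sets out from 7 and returns at 13. Asymmetric Baeyer–Villiger oxidation of cyclobutanone 7 (chiral BINOL-derived phosphoric acid, aqueous H2O2) should give (4R)-γ-lactone F1, so that the desymmetrisation rests on which CH2 migrates. Aminolysis with MeNH(OMe)·HCl and iPrMgCl should give hydroxy Weinreb amide F2, and an Appel reaction (I2, PPh3, imidazole) the primary iodide F3. Isopropenylmagnesium bromide should then give α-methyl enone F4. Tin hydride radical cyclisation (Bu3SnH, AIBN, slow addition) should close the same C6–C5 bond by 6-endo attack of the primary radical on the enone terminus and give 2-methylcyclohexanone F5. The more substituted trimethylsilyl enol ether F6 (TMSCl, NaI, Et3N) and Saegusa–Ito dehydrogenation with Pd(OAc)2 should then lead back to 13.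

Step 7. Carbometalation of the hindered tertiary propargylic alkoxide may be sluggish, the chelate may be lost so that regio- and stereocontrol erode, and chlorination of the vinylmagnesium species may be incomplete. The fallback sets out from 8 and returns at 13. Negishi zirconium-catalysed methylalumination of the alkyne (Me3Al, Cp2ZrCl2, on the aluminium alkoxide) is a syn addition that needs no chelate; quenching with N-chlorosuccinimide should give the (E)-chloroalkene F7. F7 is taken through step 8 unchanged, because the alkene geometry is lost in the rhodium enolate.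

Step 1. Oxidation and capture of a non-stabilised secondary radical may be inefficient, with protodecarboxylation of 1 or hydrodebromination of 2 taking over. The fallback sets out from 1 and returns at 3. Acid 1 is converted into its N-hydroxyphthalimide ester F8 (N-hydroxyphthalimide, DIC, DMAP cat.). F8 is then coupled with 2 in a thermal nickel-catalysed reductive cross-electrophile coupling (NiBr2·glyme, dtbbpy, Zn, DMA), which forms the same radical by single-electron reduction instead of photochemical oxidation.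

Further compounds
F1 | step 8 | (4R)-4-[(3R)-3-(tert-butyldimethylsilyloxy)-6-methylhepta-1,5-dien-2-yl]oxolan-2-one | C=C([C@@H](CC=C(C)C)O[Si](C)(C)C(C)(C)C)[C@@H]1COC(=O)C1
F2 | step 8 | (3R,5R)-5-(tert-butyldimethylsilyloxy)-3-(hydroxymethyl)-N-methoxy-N,8-dimethyl-4-methylidenenon-7-enamide | CON(C)C(=O)C[C@@H](CO)C(=C)[C@@H](CC=C(C)C)O[Si](C)(C)C(C)(C)C
F3 | step 8 | (3R,5R)-5-(tert-butyldimethylsilyloxy)-3-(iodomethyl)-N-methoxy-N,8-dimethyl-4-methylidenenon-7-enamide | CON(C)C(=O)C[C@@H](CI)C(=C)[C@@H](CC=C(C)C)O[Si](C)(C)C(C)(C)C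
F4 | step 8 | (5R,7R)-7-(tert-butyldimethylsilyloxy)-5-(iodomethyl)-2,10-dimethyl-6-methylideneundeca-1,9-dien-3-one | C=C(C)C(=O)C[C@@H](CI)C(=C)[C@@H](CC=C(C)C)O[Si](C)(C)C(C)(C)C
F5 | step 8 | (5R)-5-[(3R)-3-(tert-butyldimethylsilyloxy)-6-methylhepta-1,5-dien-2-yl]-2-methylcyclohexan-1-one (both C2 epimers) | C=C([C@@H](CC=C(C)C)O[Si](C)(C)C(C)(C)C)[C@@H]1CCC(C)C(=O)C1
F6 | step 8 | trimethylsilyl enol ether of F5 toward the methyl-bearing carbon | C=C([C@@H](CC=C(C)C)O[Si](C)(C)C(C)(C)C)[C@@H]1CCC(C)=C(O[Si](C)(C)C)C1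
F7 | step 7 | cis-1-[(E)-1-chloroprop-1-en-2-yl]-3-[(3R)-3-(tert-butyldimethylsilyloxy)-6-methylhepta-1,5-dien-2-yl]cyclobutan-1-ol | O[C@@]1(/C(C)=C/Cl)C[C@@H](C(=C)[C@@H](CC=C(C)C)O[Si](C)(C)C(C)(C)C)C1
F8 | step 1 | 1,3-dioxoisoindolin-2-yl 3-oxocyclobutane-1-carboxylate | O=C1CC(C1)C(=O)ON1C(=O)c2ccccc2C1=O
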